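**Plan**
- Retrosynthesis: the three O–Si bonds are removed first; the only skeletal cut is then C5'–C1'' between ring B and the geranyl chain, which leads back to (S)-eriodictyol, geraniol and a diboron reagent.
- Enabling feature: once O3' and O4' are bridged by one silicon atom into a five-membered ring, C5'–H is the only aryl C–H bond whose single ortho neighbour is a tied-back oxygen. C6–H and C8–H of ring A each sit between two oxygens, and C2'–H and C6'–H flank the C1'–C2 bond.
- Forward: rings A, B and C are bought intact. The catechol is bridged, O7 is silylated, geraniol is converted into its methyl carbonate, and the chain is joined in one flask by C5'–H borylation followed by allyl–aryl coupling. Fluoride then frees the phenols.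
- Stereochemistry: C2 (S) comes from the chiral pool and never meets a free strong base; the 2''E alkene comes from geraniol.

Key step: step 4

Assumption: commercial (S)-eriodictyol is taken as enantiomerically pure at C2, so the route only has to preserve this centre.

Step 1
Reactants: 1 (S)-eriodictyol
Product: 2 (2S)-3',4'-O-(di-tert-butylsilylene)eriodictyol
Conditions: tBu2Si(OTf)2 (1.05 equiv, slow addition), pyridine (3 equiv), DMF, −40 to 0 °C; pH 7 buffer work-up
Reagents that add atoms: di-tert-butylsilyl bis(trifluoromethanesulfonate), CC(C)(C)[Si](OS(=O)(=O)C(F)(F)F)(OS(=O)(=O)C(F)(F)F)C(C)(C)C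
Why: O-silylation with a silyl bis-triflate (cyclic silylene formation): the ortho-dihydroxy unit of ring B should take up the reagent twice, the second Si–O bond closing the five-membered 1,3,2-dioxasilole intramolecularly, while the electron-poor 7-OH and the hydrogen-bonded 5-OH are poor nucleophiles under the weak base pyridine, which also leaves C2 untouched.

Step 2
Reactants: 2 (2S)-3',4'-O-(di-tert-butylsilylene)eriodictyol
Product: 3 (2S)-3',4'-O-(di-tert-butylsilylene)-7-O-(triisopropylsilyl)eriodictyol
Conditions: TIPSCl (1.2 equiv), imidazole (2.5 equiv), DMF, 0 °C to rt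
Reagents that add atoms: triisopropylsilyl chloride, CC(C)[Si](Cl)(C(C)C)C(C)C
Why: Silyl chloride/imidazole O-silylation: the acidic 7-OH para to the C4 carbonyl should be silylated while the 5-OH stays locked in its hydrogen bond to that carbonyl, and the bulky triisopropylsilyl group is chosen because it shields C6–H and C8–H and resists methoxide better than a tert-butyldimethylsilyl group.

Step 3
Reactants: 4 geraniol
Product: 5 (E)-geranyl methyl carbonate
Conditions: ClCO2Me (1.3 equiv), pyridine (2 equiv), CH2Cl2, 0 °C to rt
Reagents that add atoms: methyl chloroformate, COC(=O)Cl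
Why: Acylation of a primary allylic alcohol with a chloroformate (carbonate formation) does not ionise the allylic C–O bond, so the 2E alkene should be carried over unchanged.

Step 4
Reactants: 3 (2S)-3',4'-O-(di-tert-butylsilylene)-7-O-(triisopropylsilyl)eriodictyol; 5 (E)-geranyl methyl carbonate; 6 bis(pinacolato)diboron
Product: 10 (2S)-5'-geranyl-3',4'-O-(di-tert-butylsilylene)-7-O-(triisopropylsilyl)eriodictyol, via 5-O-boryl ester 7 (not isolated), via C5'-pinacol boronate 8 (not isolated), via geranylated 5-O-boryl ester 9 (not isolated)
Conditions: 6 (1.2 equiv), [Ir(OMe)(cod)]2 (2.5 mol%), 4,4'-di-tert-butyl-2,2'-bipyridine (5 mol%), THF, 65 °C; volatiles removed in vacuo; then 5 (1.6 equiv), Pd2(dba)3 (2.5 mol%), PPh3 (10 mol%), THF, 50 °C; aq. NH4Cl work-up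
Reagents that add atoms: none
Why: The tris(boryl) complex of trivalent iridium formed from [Ir(OMe)(cod)]2, the bipyridine and 6 should first cap the chelated 5-OH as its O-Bpin ester (7) and then cleave one aryl C–H bond by oxidative addition, C–B reductive elimination giving boronate 8 with H2 as the only by-product. After the volatile pinacolborane has been stripped (it would otherwise reduce the allyl complex), zerovalent palladium ionises carbonate 5 with loss of CO2 (Tsuji–Trost ionisation) to a geranyl π-allyl methoxide of divalent palladium, whose methoxide bridges to the aryl boron, the aryl group is transferred, and reductive elimination at the unsubstituted allyl terminus forms C5'–C1'' (9, hydrolysed to 10 on work-up). The closest known reactions are the iridium-catalysed borylation of 5-substituted 1,3-benzodioxoles at the C–H ortho to the ring oxygen and the base-free Suzuki–Miyaura-type coupling of arylboronates with allylic carbonates, here run as a one-pot C–H borylation/cross-coupling. No ring is closed and no stereocentre is created: C2 should stay S because no external base is present, and the 2''E alkene should be kept because the syn π-allyl complex couples at its CH2 terminus faster than it isomerises. The step needs one of five aryl C–H bonds to react, and sterics secure it: C6–H and C8–H each lie between two oxygens (OBpin/OTIPS and OTIPS/O1), C2'–H lies between O3' and C1', C6'–H is ortho to the branched C2, whereas C5'–H has as its only ortho neighbour O4', tied back in the five-membered dioxasilole whose tert-butyl groups stand above and below the ring plane, away from that bond. Linear over branched coupling follows from the same preference of the aryl–allyl reductive elimination for the less substituted terminus.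

Step 5
Reactants: 10 (2S)-5'-geranyl-3',4'-O-(di-tert-butylsilylene)-7-O-(triisopropylsilyl)eriodictyol
Product: 11 isonymphaeol B
Conditions: Et3N·3HF (6 equiv), THF/MeCN, 0 °C to rt, under argon; pH 7 buffer work-up
Reagents that add atoms: none
Why: Fluoride-induced desilylation: HF–amine should cleave all three aryl O–Si bonds through strong Si–F bond formation in a nearly neutral medium that cannot enolise C3 or open ring C (C2 stays S) and is too weakly acidic to protonate the trisubstituted alkenes of the geranyl chain.

**Compound list**
1 | (S)-eriodictyol, (2S)-2-(3,4-dihydroxyphenyl)-5,7-dihydroxychroman-4-one | Oc1ccc([C@@H]2CC(=O)c3c(O)cc(O)cc3O2)cc1O | starting material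
2 | (2S)-3',4'-O-(di-tert-butylsilylene)eriodictyol, (2S)-2-(2,2-di-tert-butyl-1,3,2-benzodioxasilol-5-yl)-5,7-dihydroxychroman-4-one | CC(C)(C)[Si]1(C(C)(C)C)Oc2ccc([C@@H]3CC(=O)c4c(O)cc(O)cc4O3)cc2O1 | intermediate
3 | (2S)-3',4'-O-(di-tert-butylsilylene)-7-O-(triisopropylsilyl)eriodictyol (5-OH free) | CC(C)(C)[Si]1(C(C)(C)C)Oc2ccc([C@@H]3CC(=O)c4c(O)cc(O[Si](C(C)C)(C(C)C)C(C)C)cc4O3)cc2O1 | intermediate
4 | geraniol, (2E)-3,7-dimethylocta-2,6-dien-1-ol | CC(C)=CCC/C(C)=C/CO | starting material
5 | (E)-geranyl methyl carbonate | CC(C)=CCC/C(C)=C/COC(=O)OC | intermediate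
6 | bis(pinacolato)diboron | CC1(C)OB(B2OC(C)(C)C(C)(C)O2)OC1(C)C | starting material
7 | 5-O-(pinacolatoboryl) ester of 3 | CC(C)(C)[Si]1(C(C)(C)C)Oc2ccc([C@@H]3CC(=O)c4c(OB5OC(C)(C)C(C)(C)O5)cc(O[Si](C(C)C)(C(C)C)C(C)C)cc4O3)cc2O1 | intermediate (not isolated)
8 | C5'-pinacol boronate of 7 (5-O-Bpin, 5'-C-Bpin, 2S) | CC(C)(C)[Si]1(C(C)(C)C)Oc2c(B5OC(C)(C)C(C)(C)O5)cc([C@@H]3CC(=O)c4c(OB5OC(C)(C)C(C)(C)O5)cc(O[Si](C(C)C)(C(C)C)C(C)C)cc4O3)cc2O1 | intermediate (not isolated)
9 | 5-O-(pinacolatoboryl) ester of 10 (5'-(2E)-geranyl, 2S) | CC(C)(C)[Si]1(C(C)(C)C)Oc2c(C/C=C(\C)CCC=C(C)C)cc([C@@H]3CC(=O)c4c(OB5OC(C)(C)C(C)(C)O5)cc(O[Si](C(C)C)(C(C)C)C(C)C)cc4O3)cc2O1 | intermediate (not isolated)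
10 | (2S)-5'-[(2E)-geranyl]-3',4'-O-(di-tert-butylsilylene)-7-O-(triisopropylsilyl)eriodictyol | CC(C)(C)[Si]1(C(C)(C)C)Oc2c(C/C=C(\C)CCC=C(C)C)cc([C@@H]3CC(=O)c4c(O)cc(O[Si](C(C)C)(C(C)C)C(C)C)cc4O3)cc2O1 | intermediate
11 | isonymphaeol B, (2S)-2-{3-[(2E)-3,7-dimethylocta-2,6-dien-1-yl]-4,5-dihydroxyphenyl}-5,7-dihydroxychroman-4-one | CC(C)=CCC/C(C)=C/Cc1cc([C@@H]2CC(=O)c3c(O)cc(O)cc3O2)cc(O)c1O | target

**Count**
Total steps: 5. Longest linear sequence: 4 steps (1 → 2 → 3 → 10 → 11); step 3 is a one-step side branch.

**Steps most likely to fail**

Step 4. The hindered ortho-silyloxy pinacol boronate may transmetalate slowly under base-free conditions. Protodeboronation, O-geranylation of ring A oxygens by the π-allyl complex and methoxide-induced loss of silicon could then compete; a sluggish C–H activation next to the di-tert-butylsilylene would show up at the same stage. The fallback sets out from 3 and returns to the route at 10. The iridium stage is run alone as in step 4 (through 7 and 8) and worked up with aqueous NH4Cl, so that the O–B bond is hydrolysed and the C5'-pinacol boronate F1 is isolated; this also allows the site of borylation to be proven before the chain is committed. The pinacol ester is cleaved with NaIO4 and NH4OAc in acetone/water at rt to the free boronic acid F2. F2 is then coupled with geraniol 4 itself under Pd(PPh3)4 in THF at 60–70 °C without base: the Lewis-acidic boronic acid activates the allylic hydroxyl for ionisation by zerovalent palladium, and the resulting hydroxide of divalent palladium transmetalates directly, so no free alkoxide appears. This direct allylic alcohol/arylboronic acid coupling is known chemistry and should give 10 as the linear E isomer.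

Step 1. The bis-triflate may be intercepted by the acidic 7-OH, or may bridge two flavanone molecules before the five-membered ring closes, giving mixed silyl ethers and oligomers. The fallback sets out from 1 and returns at 3 by reversing the order of protection. The 7-OH, the only phenol that a weak base ionises appreciably, is capped first with TIPSCl (1.0 equiv) and imidazole in DMF at −20 °C to give (2S)-7-O-(triisopropylsilyl)eriodictyol F3. Only the catechol is then left to react with tBu2Si(OTf)2 and pyridine in DMF at −40 to 0 °C, which should give 3 directly.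

Step 5. The freed, electron-rich catechol may oxidise to the ortho-quinone during work-up and streak on silica, and half-cleaved fluorosilyl ethers may be hard to separate from the polar tetraphenol. The fallback sets out from 10 and returns at 11 by capture and release. Desilylation is run as in step 5, and the crude product is acetylated at once with Ac2O and pyridine at 0 °C to the 7,3',4'-triacetate F4 (the hydrogen-bonded 5-OH should stay free). F4 is an air-stable, non-polar compound that can be purified at leisure. The phenols are then released with NH4OAc in aqueous MeOH at rt, a neutral phenolic acetate cleavage that should not touch C2, giving 11.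

**Further compounds**
F1 | step 4 | (2S)-5'-(pinacolatoboryl)-3',4'-O-(di-tert-butylsilylene)-7-O-(triisopropylsilyl)eriodictyol | CC(C)(C)[Si]1(C(C)(C)C)Oc2c(B5OC(C)(C)C(C)(C)O5)cc([C@@H]3CC(=O)c4c(O)cc(O[Si](C(C)C)(C(C)C)C(C)C)cc4O3)cc2O1
F2 | step 4 | (2S)-3',4'-O-(di-tert-butylsilylene)-7-O-(triisopropylsilyl)eriodictyol-5'-boronic acid | CC(C)(C)[Si]1(C(C)(C)C)Oc2c(B(O)O)cc([C@@H]3CC(=O)c4c(O)cc(O[Si](C(C)C)(C(C)C)C(C)C)cc4O3)cc2O1
F3 | step 1 | (2S)-7-O-(triisopropylsilyl)eriodictyol | Oc1ccc([C@@H]2CC(=O)c3c(O)cc(O[Si](C(C)C)(C(C)C)C(C)C)cc3O2)cc1O
F4 | step 5 | (2S)-5'-[(2E)-geranyl]eriodictyol 7,3',4'-triacetate | CC(C)=CCC/C(C)=C/Cc1cc([C@@H]2CC(=O)c3c(O)cc(OC(C)=O)cc3O2)cc(OC(C)=O)c1OC(C)=O
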